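**Strategy.** Both halves are the same enantiopure phenol, (2R,3S)-3-(3,5-dihydroxy-2-methylphenyl)butan-2-ol, whose two stereocentres come from (2S,3S)-2,3-epoxybutane. One copy is closed to the isochroman with formaldehyde and joined through a CH2 bridge to C7 of a second, still open copy. The last ring, the pyran of the quinone methide half, is then built by a [5+1] annulation. Triethyl orthoformate inserts C1 between the single remaining aromatic CH (the future C8a, ortho to the C8 hydroxyl and next to C4a) and the C3 hydroxyl. This forms C8a–C1 and C1–O2 and unmasks the vinylogous acid C8=O/C6–OH in the same operation, without protecting groups.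

Key step: step 6

Assumption: 1-bromo-3,5-dimethoxy-2-methylbenzene and (2S,3S)-2,3-epoxybutane are taken as catalogue compounds; ring atoms of both halves are numbered as in 2-benzopyran (C1, O2, C3, C4, C4a, C5–C8, C8a).

Step 1
Reactants: 1 1-bromo-3,5-dimethoxy-2-methylbenzene; 2 (2S,3S)-2,3-dimethyloxirane (trans-2,3-epoxybutane)
Product: 4 (2S,3S)-3-(3,5-dimethoxy-2-methylphenyl)butan-2-ol, via aryl Grignard reagent 3 (not isolated)
Conditions: Mg, THF, reflux; then CuI (10 mol%), 2 (1.5 equiv), −30 °C → rt; sat. aq. NH4Cl
Reagents that add atoms: none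
Why: Copper-catalysed SN2 opening of the C2-symmetric epoxide by the aryl Grignard reagent (both epoxide carbons are equivalent, so there is no regiochemical issue) should proceed with inversion at the attacked carbon and give the erythro alcohol, the benzylic centre (S) being set by inversion and the carbinol centre (S) carried over from the epoxide.

Step 2
Reactants: 4 (2S,3S)-3-(3,5-dimethoxy-2-methylphenyl)butan-2-ol
Product: 5 (2R,3S)-3-(3,5-dimethoxy-2-methylphenyl)butan-2-yl formate
Conditions: HCO2H, PPh3, DIAD, THF, 0 °C → rt
Reagents that add atoms: formic acid OC=O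
Why: Mitsunobu reaction, in which formate displaces the alkoxyphosphonium group by SN2, should invert the carbinol centre to R and so convert the erythro into the required threo series, while the benzylic centre is not touched.

Step 3
Reactants: 5 (2R,3S)-3-(3,5-dimethoxy-2-methylphenyl)butan-2-yl formate
Product: 7 (2R,3S)-3-(3,5-dihydroxy-2-methylphenyl)butan-2-ol, via dihydroxy formate 6 (not isolated)
Conditions: BBr3, CH2Cl2, −78 → 0 °C; then MeOH, rt
Reagents that add atoms: none
Why: BBr3 cleavage of both aryl methyl ethers should be followed, on the methanol quench, by HBr-catalysed methanolysis of the labile formate, which until then shields the secondary alcohol from bromination; no bond to either stereocentre is broken.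

Step 4
Reactants: 7 (2R,3S)-3-(3,5-dihydroxy-2-methylphenyl)butan-2-ol
Product: 8 (3R,4S)-3,4,5-trimethyl-3,4-dihydro-1H-2-benzopyran-6,8-diol
Conditions: (CH2O)n (1.0 equiv), TsOH·H2O (5 mol%), MeCN (0.02 M), rt
Reagents that add atoms: formaldehyde (as paraformaldehyde) C=O
Why: Phenolic oxa-Pictet–Spengler reaction, in which the hemiacetal at the secondary hydroxyl ionises to an oxocarbenium ion that is attacked by the ring carbon next to the side chain (para to one hydroxyl, ortho to the other), should close the isochroman ring with both stereocentres retained because neither of their bonds is broken.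

Step 5
Reactants: 8 (3R,4S)-3,4,5-trimethyl-3,4-dihydro-1H-2-benzopyran-6,8-diol; 7 (2R,3S)-3-(3,5-dihydroxy-2-methylphenyl)butan-2-ol
Product: 11 (3R,4S)-7-({2,6-dihydroxy-4-[(2S,3R)-3-hydroxybutan-2-yl]-3-methylphenyl}methyl)-3,4,5-trimethyl-3,4-dihydro-1H-2-benzopyran-6,8-diol, via Mannich base 9 (not isolated), via ortho-quinone methide 10 (not isolated)
Conditions: Me2N=CH2+ I− (1.05 equiv), Et3N, CH2Cl2, 0 °C → rt; then 7 (2 equiv), 1,4-dioxane, 100 °C
Reagents that add atoms: N,N-dimethylmethyleneiminium iodide (Eschenmoser's salt) C[N+](C)=C.[I-]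
Why: Mannich aminomethylation at C7, the only free ring carbon of 8, followed by thermal loss of dimethylamine should give an ortho-quinone methide that C-alkylates 7 at the unhindered carbon between its two hydroxyls (its other free position is shielded by the branched side chain), as in Mannich-base couplings to unsymmetrical methylene-bis-phenols.

Step 6
Reactants: 11 (3R,4S)-7-({2,6-dihydroxy-4-[(2S,3R)-3-hydroxybutan-2-yl]-3-methylphenyl}methyl)-3,4,5-trimethyl-3,4-dihydro-1H-2-benzopyran-6,8-diol
Product: 13 dicitrinone I, via 1-ethoxy acetal 12 (not isolated)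
Conditions: HC(OEt)3 (5 equiv), TFA (1 equiv), CH2Cl2, 0 °C → rt; then H2O
Reagents that add atoms: triethyl orthoformate CCOC(OCC)OCC
Why: Acid-catalysed exchange should place the orthoformate carbon on the C3 hydroxyl as a tethered dialkoxycarbenium ion, which is attacked by the only unsubstituted ring carbon (future C8a, ortho to C8–OH and para to C6–OH) to give the 1-ethoxy acetal 12; loss of ethanol then gives the 6,8-dihydroxy-2-benzopyrylium ion, and loss of the C8–OH proton gives the quinone methide. The closest known reaction type is the orthoformate-mediated formylative cyclisation of 5-(3-hydroxybutan-2-yl)resorcinols to 6-hydroxy-isochromen-8-one quinone methides, that is, an oxa-Pictet–Spengler reaction at the formate oxidation level ([5+1]). The pyran ring closes by 6-endo-trig attack of the arene carbon on the tethered carboxonium carbon (should C-formylation come first, 6-exo-trig hemiacetalisation leads to the same acetal 12). No new stereocentre persists because C1 ends as sp2, and C3 and C4 are retained because neither the C3–O nor the C4–C4a bond is broken. The step needs site selectivity, which is secured because 11 carries a single aromatic C–H (the isochroman half is fully substituted) and this C–H sits next to the delivering hydroxyl; orthoesters formed at the phenols are reversible and are hydrolysed on work-up.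

**Compound list**

1 | 1-bromo-3,5-dimethoxy-2-methylbenzene | Cc1c(Br)cc(OC)cc1OC | starting material
2 | (2S,3S)-2,3-dimethyloxirane | C[C@@H]1O[C@H]1C | starting material
3 | (3,5-dimethoxy-2-methylphenyl)magnesium bromide, formed in the flask | Cc1c([Mg]Br)cc(OC)cc1OC | intermediate
4 | (2S,3S)-3-(3,5-dimethoxy-2-methylphenyl)butan-2-ol | C[C@H](O)[C@@H](C)c1cc(OC)cc(OC)c1C | intermediate
5 | (2R,3S)-3-(3,5-dimethoxy-2-methylphenyl)butan-2-yl formate | C[C@@H](OC=O)[C@@H](C)c1cc(OC)cc(OC)c1C | intermediate
6 | (2R,3S)-3-(3,5-dihydroxy-2-methylphenyl)butan-2-yl formate, formed in the flask | C[C@@H](OC=O)[C@@H](C)c1cc(O)cc(O)c1C | intermediate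
7 | (2R,3S)-3-(3,5-dihydroxy-2-methylphenyl)butan-2-ol | C[C@@H](O)[C@@H](C)c1cc(O)cc(O)c1C | intermediate
8 | (3R,4S)-3,4,5-trimethyl-3,4-dihydro-1H-2-benzopyran-6,8-diol | Oc1cc(O)c2c(c1C)[C@H](C)[C@@H](C)OC2 | intermediate
9 | (3R,4S)-7-[(dimethylamino)methyl]-3,4,5-trimethyl-3,4-dihydro-1H-2-benzopyran-6,8-diol, formed in the flask | CN(C)Cc1c(O)c(C)c2c(c1O)CO[C@H](C)[C@H]2C | intermediate
10 | (3R,4S)-6-hydroxy-3,4,5-trimethyl-7-methylidene-3,4-dihydro-1H-2-benzopyran-8(7H)-one, ortho-quinone methide formed in the flask | C=C1C(O)=C(C)C2=C(CO[C@H](C)[C@H]2C)C1=O | intermediate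
11 | (3R,4S)-7-({2,6-dihydroxy-4-[(2S,3R)-3-hydroxybutan-2-yl]-3-methylphenyl}methyl)-3,4,5-trimethyl-3,4-dihydro-1H-2-benzopyran-6,8-diol | C[C@@H](O)[C@@H](C)c1cc(O)c(Cc2c(O)c(C)c3c(c2O)CO[C@H](C)[C@H]3C)c(O)c1C | intermediate
12 | (3R,4S)-1-ethoxy-7-{[(3R,4S)-6,8-dihydroxy-3,4,5-trimethyl-3,4-dihydro-1H-2-benzopyran-7-yl]methyl}-3,4,5-trimethyl-3,4-dihydro-1H-2-benzopyran-6,8-diol, both C1 epimers, formed in the flask | CCOC1O[C@H](C)[C@@H](C)c2c(C)c(O)c(Cc3c(O)c(C)c4c(c3O)CO[C@H](C)[C@H]4C)c(O)c21 | intermediate
13 | dicitrinone I, (3R,4S)-7-{[(3R,4S)-6,8-dihydroxy-3,4,5-trimethyl-3,4-dihydro-1H-2-benzopyran-7-yl]methyl}-6-hydroxy-3,4,5-trimethyl-3,4-dihydro-8H-2-benzopyran-8-one | CC1=C2C(=CO[C@H](C)[C@H]2C)C(=O)C(Cc2c(O)c(C)c3c(c2O)CO[C@H](C)[C@H]3C)=C1O | target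

**Step count.** Total: 6 steps. Longest linear sequence: 6 steps (1 → 2 → 3 → 4 → 5 → 6; compound 7 enters a second time in step 5).

**Steps most likely to fail**

1. Step 5. The C-alkylation of 7 may occur with poor site selectivity (attack at the ring carbon next to the side chain, or O-alkylation), and the quinone methide 10 may condense with unreacted 8 to the symmetric dimer. The fallback fixes the position by directed ortho-metalation. It sets out from 4: n-BuLi (2.2 equiv)/TMEDA in THF should lithiate between the two methoxy groups, and Eschenmoser's salt should then give (2S,3S)-3-{4-[(dimethylamino)methyl]-3,5-dimethoxy-2-methylphenyl}butan-2-ol F1. Mitsunobu inversion with formic acid should give (2R,3S)-3-{4-[(dimethylamino)methyl]-3,5-dimethoxy-2-methylphenyl}butan-2-yl formate F2. BBr3, then MeOH, should give the phenolic Mannich base (2R,3S)-3-{4-[(dimethylamino)methyl]-3,5-dihydroxy-2-methylphenyl}butan-2-ol F3. Heating F3 with 8, whose only free ring carbon is C7, in dioxane should give the bridge with the roles of the two partners reversed, and the route is rejoined at 11.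

2. Step 6. The acid may cleave or scramble the electron-rich diarylmethane bridge, or formylation at the hindered C–H may stay incomplete. The fallback reverses the order of ring closure and bridging. It sets out from 7, which with HC(OEt)3/TFA should give the quinone methide (3R,4S)-6-hydroxy-3,4,5-trimethyl-3,4-dihydro-8H-2-benzopyran-8-one (decarboxycitrinin) F4 by the same tethered [5+1] closure. The Mannich base 9 is made from 8 as in the first half of step 5, but isolated. Heating F4 with 9 should generate 10, to which C7 of F4, its only nucleophilic carbon, adds in a conjugate manner; the route is rejoined at 13. The pyran ring is still the last ring to be closed.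

3. Step 4. Formaldehyde may attack the carbon between the hydroxyls of 7, and product 8 may condense further at C7, leading to oligomers. The fallback closes the ring before the phenols are unmasked, so that only tethered delivery is possible. It sets out from 5: K2CO3/MeOH should give (2R,3S)-3-(3,5-dimethoxy-2-methylphenyl)butan-2-ol F5. Dimethoxymethane/BF3·OEt2 in CH2Cl2 (oxa-Pictet–Spengler through the methoxymethyl ether) should give (3R,4S)-6,8-dimethoxy-3,4,5-trimethyl-3,4-dihydro-1H-2-benzopyran F6. NaSEt in DMF at 140 °C should then cleave both methyl ethers without touching the benzylic ring ether, and the route is rejoined at 8.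

**Further compounds**

F1 | step 5 | (2S,3S)-3-{4-[(dimethylamino)methyl]-3,5-dimethoxy-2-methylphenyl}butan-2-ol | C[C@H](O)[C@@H](C)c1cc(OC)c(CN(C)C)c(OC)c1C
F2 | step 5 | (2R,3S)-3-{4-[(dimethylamino)methyl]-3,5-dimethoxy-2-methylphenyl}butan-2-yl formate | C[C@@H](OC=O)[C@@H](C)c1cc(OC)c(CN(C)C)c(OC)c1C
F3 | step 5 | (2R,3S)-3-{4-[(dimethylamino)methyl]-3,5-dihydroxy-2-methylphenyl}butan-2-ol | C[C@@H](O)[C@@H](C)c1cc(O)c(CN(C)C)c(O)c1C
F4 | step 6 | (3R,4S)-6-hydroxy-3,4,5-trimethyl-3,4-dihydro-8H-2-benzopyran-8-one (decarboxycitrinin) | CC1=C2C(=CO[C@H](C)[C@H]2C)C(=O)C=C1O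
F5 | step 4 | (2R,3S)-3-(3,5-dimethoxy-2-methylphenyl)butan-2-ol | C[C@@H](O)[C@@H](C)c1cc(OC)cc(OC)c1C
F6 | step 4 | (3R,4S)-6,8-dimethoxy-3,4,5-trimethyl-3,4-dihydro-1H-2-benzopyran | COc1cc(OC)c2c(c1C)[C@H](C)[C@@H](C)OC2
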